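**Retrosynthetic overview**

- Structural feature: in pyranone ring C the C4 carbonyl lies between aryl carbon C4a and C3, and ring oxygen O1 joins C8a to C2, which carries guaiacyl ring B.
- Key disconnection: C4a–C4, C4–C3 and O1–C2 are cut together, giving iodophenol 10 (C4a–I beside the only free phenol, the future O1), carbon monoxide (C4) and arylacetylene 13 (C3, C2, ring B). Ring C is the only ring formed; rings A and B come from 1 and vanillin.
- Iodophenol 10 from symmetric aldehyde 1: MOM protection, Baeyer–Villiger (unveils the future O-5), iodination ortho to that phenol (one site by symmetry), silylation, MOM removal, then O-prenylation of the phenoxide remote from iodine. The prenyl group goes on last, so neither peracid nor iodinating agent meets the alkene.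
- Alkyne 13 from vanillin by silylation and one-carbon homologation.
- After ring closure: C3–H to C3–OH by lithiation, borylation and oxidation, then fluoride removal of both silyl groups.

Key step: step 9

Remark: the target has no stereocentre or stereogenic axis, so it is one achiral compound and needs no stereocontrol; aldehyde 1 is taken as a catalogue compound.

**Route**

Step 1
Reactants: 1 3,5-dihydroxy-4-methoxybenzaldehyde
Product: 2 4-methoxy-3,5-bis(methoxymethoxy)benzaldehyde
Conditions: MOMCl, i-Pr2NEt, CH2Cl2, 0 °C → rt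
Reagents that add atoms: chloromethyl methyl ether, COCCl
Why: Williamson-type O-alkylation of two unhindered, non-chelated phenols; acetal ethers are chosen over esters because they leave the aryl group electron-rich enough to migrate in the next step.

Step 2
Reactants: 2 4-methoxy-3,5-bis(methoxymethoxy)benzaldehyde
Product: 4 4-methoxy-3,5-bis(methoxymethoxy)phenol, via aryl formate 3 (not isolated)
Conditions: mCPBA, CH2Cl2, 0 °C → rt; then K2CO3 (cat.), MeOH, rt
Reagents that add atoms: meta-chloroperbenzoic acid, OOC(=O)c1cccc(Cl)c1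
Why: Baeyer–Villiger (Dakin-type) oxidation in which the 3,4,5-trialkoxyaryl group should migrate in preference to hydride, as it does for 3,4,5-trimethoxybenzaldehyde, followed by transesterification of the formate; no alkene is present yet for the peracid to attack.

Step 3
Reactants: 4 4-methoxy-3,5-bis(methoxymethoxy)phenol
Product: 5 2-iodo-4-methoxy-3,5-bis(methoxymethoxy)phenol
Conditions: NIS (1.0 equiv), CH2Cl2, −20 → 0 °C, dark
Reagents that add atoms: N-iodosuccinimide, O=C1CCC(=O)N1I
Why: Electrophilic aromatic iodination ortho to the free phenol; the para position is blocked by OMe and the two ortho positions are equivalent, so only one mono-iodide can form, with iodine between the future O-5 and O-1 carbons.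

Step 4
Reactants: 5 2-iodo-4-methoxy-3,5-bis(methoxymethoxy)phenol
Product: 6 [2-iodo-4-methoxy-3,5-bis(methoxymethoxy)phenoxy]triisopropylsilane
Conditions: TIPSCl, imidazole, DMF, rt
Reagents that add atoms: triisopropylsilyl chloride, CC(C)[Si](Cl)(C(C)C)C(C)C
Why: Silylation of the ortho-iodophenol; TIPS is used because this ether must outlast methanolic acid, a sodium phenoxide in DMF and the amine/DBU medium of the annulation, where a TBS aryl ether would be at risk.

Step 5
Reactants: 6 [2-iodo-4-methoxy-3,5-bis(methoxymethoxy)phenoxy]triisopropylsilane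
Product: 7 4-iodo-2-methoxy-5-[(triisopropylsilyl)oxy]benzene-1,3-diol
Conditions: HCl (cat.), MeOH–THF, rt
Reagents that add atoms: none
Why: Acid-catalysed transacetalisation of both MOM ethers to dimethoxymethane; the aryl TIPS ether, aryl iodide and methyl ether should be inert to dilute methanolic HCl.

Step 6
Reactants: 7 4-iodo-2-methoxy-5-[(triisopropylsilyl)oxy]benzene-1,3-diol; 8 prenyl bromide
Product: 10 2-iodo-6-methoxy-5-[(3-methylbut-2-en-1-yl)oxy]-3-[(triisopropylsilyl)oxy]phenol, via disodium diolate 9 (not isolated)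
Conditions: NaH (2.2 equiv), DMF, 0 °C; 8 (1.0 equiv), −20 → 0 °C; AcOH quench
Reagents that add atoms: none
Why: Williamson etherification of the dianion, in which the phenoxide para to iodine is the more basic and less hindered one (the other is stabilised by ortho-iodine and wedged between I and OMe), so one equivalent of prenyl bromide in DMF should O-alkylate there.

Step 7
Reactants: 11 vanillin
Product: 12 3-methoxy-4-[(triisopropylsilyl)oxy]benzaldehyde
Conditions: TIPSCl, imidazole, DMF, rt
Reagents that add atoms: triisopropylsilyl chloride, CC(C)[Si](Cl)(C(C)C)C(C)C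
Why: Silylation of an acidic, unhindered phenol; the same silyl group as on ring A allows one final deprotection.

Step 8
Reactants: 12 3-methoxy-4-[(triisopropylsilyl)oxy]benzaldehyde
Product: 13 (4-ethynyl-2-methoxyphenoxy)triisopropylsilane
Conditions: TMSCHN2, LDA (commercial solution), THF, −78 °C → rt
Reagents that add atoms: trimethylsilyldiazomethane, C[Si](C)(C)C=[N+]=[N-]
Why: Colvin rearrangement (addition of lithiated TMS-diazomethane, Peterson-type loss of silanolate, loss of N2 and 1,2-hydride shift of the alkylidene carbene); it avoids methoxide, which would strip a silyl ether from a para-formylphenol.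

Step 9
Reactants: 10 2-iodo-6-methoxy-5-[(3-methylbut-2-en-1-yl)oxy]-3-[(triisopropylsilyl)oxy]phenol; 13 (4-ethynyl-2-methoxyphenoxy)triisopropylsilane
Product: 16 8-methoxy-2-{3-methoxy-4-[(triisopropylsilyl)oxy]phenyl}-7-[(3-methylbut-2-en-1-yl)oxy]-5-[(triisopropylsilyl)oxy]-4H-chromen-4-one, via hydroxyaryl ynone 14 (not isolated), via diethylamino enone 15 (not isolated)
Conditions: PdCl2(PPh3)2 (5 mol%), dppp (5 mol%), thiourea (5 mol%), CO (1 atm), DBU (2 equiv), Et2NH, 40–50 °C
Reagents that add atoms: carbon monoxide, [C-]#[O+]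
Why: Pd(0) adds oxidatively to the C4a–I bond of 10, CO inserts to give the aroyl-palladium, and the amine-deprotonated alkyne 13 is transferred and reductively eliminated to give ynone 14, which forms C4a–C4 and C4–C3. Diethylamine then adds to the ynone at C2 to give enaminone 15, and the C8a phenoxide attacks C2 and expels the amine, forming O1–C2 and closing ring C. The closest known reaction type is the palladium-catalysed carbonylative Sonogashira annulation of ortho-iodophenols with terminal arylacetylenes in a secondary amine. Ring C closes in the 6-endo mode (6-endo-dig with respect to the ynone, addition–elimination on the enaminone), and no stereocentre is formed. The step needs 6-endo closure over 5-exo closure to the aurone, which the amine pathway secures by making C2 the only electrophilic carbon, and CO insertion over direct alkynylation, which the two ortho substituents on the aryl-palladium and the CO atmosphere favour. Only the oxygen flanked by OMe is free (O-5 is silylated, O-7 prenylated), so only the 8-methoxy isomer can form, and the trisubstituted prenyl ether is a poor π-allyl precursor while TIPS ethers tolerate the amine.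

Step 10
Reactants: 16 8-methoxy-2-{3-methoxy-4-[(triisopropylsilyl)oxy]phenyl}-7-[(3-methylbut-2-en-1-yl)oxy]-5-[(triisopropylsilyl)oxy]-4H-chromen-4-one
Product: 19 3-hydroxy-8-methoxy-2-{3-methoxy-4-[(triisopropylsilyl)oxy]phenyl}-7-[(3-methylbut-2-en-1-yl)oxy]-5-[(triisopropylsilyl)oxy]-4H-chromen-4-one, via 3-lithioflavone 17 (not isolated), via lithium trimethoxyborate 18 (not isolated)
Conditions: LDA (commercial solution), THF, −78 °C; B(OMe)3, −78 → 0 °C; AcOH, 30% H2O2, 0 °C
Reagents that add atoms: hydrogen peroxide, OO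
Why: Carbonyl-directed deprotonation of the vinylic C3–H of the flavone, borylation and oxidative C–B to C–O conversion, the known flavone-to-flavonol sequence; LDA at −78 °C should leave the prenyl and silyl ethers alone, and a short, cold peroxide treatment should not epoxidise the alkene.

Step 11
Reactants: 19 3-hydroxy-8-methoxy-2-{3-methoxy-4-[(triisopropylsilyl)oxy]phenyl}-7-[(3-methylbut-2-en-1-yl)oxy]-5-[(triisopropylsilyl)oxy]-4H-chromen-4-one
Product: 20 3,5-dihydroxy-2-(4-hydroxy-3-methoxyphenyl)-8-methoxy-7-[(3-methylbut-2-en-1-yl)oxy]-4H-chromen-4-one (CNP0210396.0)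
Conditions: TBAF, AcOH, THF, 0 °C
Reagents that add atoms: none
Why: Fluoride desilylation of both aryl TIPS ethers; the acetic acid buffer keeps the flavonol from standing as an oxidisable polyphenolate, and the prenyl ether is inert to fluoride.

**Compound list**

1 | 3,5-dihydroxy-4-methoxybenzaldehyde | COc1c(O)cc(C=O)cc1O | starting material
2 | 4-methoxy-3,5-bis(methoxymethoxy)benzaldehyde | COCOc1cc(C=O)cc(OCOC)c1OC | intermediate
3 | 4-methoxy-3,5-bis(methoxymethoxy)phenyl formate | COCOc1cc(OC=O)cc(OCOC)c1OC | intermediate (not isolated)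
4 | 4-methoxy-3,5-bis(methoxymethoxy)phenol | COCOc1cc(O)cc(OCOC)c1OC | intermediate
5 | 2-iodo-4-methoxy-3,5-bis(methoxymethoxy)phenol | COCOc1cc(O)c(I)c(OCOC)c1OC | intermediate
6 | [2-iodo-4-methoxy-3,5-bis(methoxymethoxy)phenoxy]triisopropylsilane | COCOc1cc(O[Si](C(C)C)(C(C)C)C(C)C)c(I)c(OCOC)c1OC | intermediate
7 | 4-iodo-2-methoxy-5-[(triisopropylsilyl)oxy]benzene-1,3-diol | COc1c(O)cc(O[Si](C(C)C)(C(C)C)C(C)C)c(I)c1O | intermediate
8 | prenyl bromide (1-bromo-3-methylbut-2-ene) | CC(C)=CCBr | starting material
9 | disodium 4-iodo-2-methoxy-5-[(triisopropylsilyl)oxy]benzene-1,3-diolate | COc1c([O-])cc(O[Si](C(C)C)(C(C)C)C(C)C)c(I)c1[O-].[Na+].[Na+] | intermediate (not isolated)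
10 | 2-iodo-6-methoxy-5-[(3-methylbut-2-en-1-yl)oxy]-3-[(triisopropylsilyl)oxy]phenol | COc1c(O)c(I)c(O[Si](C(C)C)(C(C)C)C(C)C)cc1OCC=C(C)C | intermediate
11 | vanillin | COc1cc(C=O)ccc1O | starting material
12 | 3-methoxy-4-[(triisopropylsilyl)oxy]benzaldehyde | COc1cc(C=O)ccc1O[Si](C(C)C)(C(C)C)C(C)C | intermediate
13 | (4-ethynyl-2-methoxyphenoxy)triisopropylsilane | C#Cc1ccc(O[Si](C(C)C)(C(C)C)C(C)C)c(OC)c1 | intermediate
14 | 1-{2-hydroxy-3-methoxy-4-[(3-methylbut-2-en-1-yl)oxy]-6-[(triisopropylsilyl)oxy]phenyl}-3-{3-methoxy-4-[(triisopropylsilyl)oxy]phenyl}prop-2-yn-1-one | COc1cc(C#CC(=O)c2c(O)c(OC)c(OCC=C(C)C)cc2O[Si](C(C)C)(C(C)C)C(C)C)ccc1O[Si](C(C)C)(C(C)C)C(C)C | intermediate (not isolated)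
15 | (E)-3-(diethylamino)-1-{2-hydroxy-3-methoxy-4-[(3-methylbut-2-en-1-yl)oxy]-6-[(triisopropylsilyl)oxy]phenyl}-3-{3-methoxy-4-[(triisopropylsilyl)oxy]phenyl}prop-2-en-1-one (drawn E; the geometry has no consequence for ring closure) | CCN(CC)/C(=C/C(=O)c1c(O)c(OC)c(OCC=C(C)C)cc1O[Si](C(C)C)(C(C)C)C(C)C)c1ccc(O[Si](C(C)C)(C(C)C)C(C)C)c(OC)c1 | intermediate (not isolated)
16 | 8-methoxy-2-{3-methoxy-4-[(triisopropylsilyl)oxy]phenyl}-7-[(3-methylbut-2-en-1-yl)oxy]-5-[(triisopropylsilyl)oxy]-4H-chromen-4-one | COc1cc(-c2cc(=O)c3c(O[Si](C(C)C)(C(C)C)C(C)C)cc(OCC=C(C)C)c(OC)c3o2)ccc1O[Si](C(C)C)(C(C)C)C(C)C | intermediate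
17 | 3-lithio derivative of 16 | COc1cc(-c2oc3c(OC)c(OCC=C(C)C)cc(O[Si](C(C)C)(C(C)C)C(C)C)c3c(=O)c2[Li])ccc1O[Si](C(C)C)(C(C)C)C(C)C | intermediate (not isolated)
18 | lithium trimethoxy(flavon-3-yl)borate derived from 17 | COc1cc(-c2oc3c(OC)c(OCC=C(C)C)cc(O[Si](C(C)C)(C(C)C)C(C)C)c3c(=O)c2[B-](OC)(OC)OC)ccc1O[Si](C(C)C)(C(C)C)C(C)C.[Li+] | intermediate (not isolated)
19 | 3-hydroxy-8-methoxy-2-{3-methoxy-4-[(triisopropylsilyl)oxy]phenyl}-7-[(3-methylbut-2-en-1-yl)oxy]-5-[(triisopropylsilyl)oxy]-4H-chromen-4-one | COc1cc(-c2oc3c(OC)c(OCC=C(C)C)cc(O[Si](C(C)C)(C(C)C)C(C)C)c3c(=O)c2O)ccc1O[Si](C(C)C)(C(C)C)C(C)C | intermediate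
20 | 3,5-dihydroxy-2-(4-hydroxy-3-methoxyphenyl)-8-methoxy-7-[(3-methylbut-2-en-1-yl)oxy]-4H-chromen-4-one (CNP0210396.0, achiral) | COc1cc(-c2oc3c(OC)c(OCC=C(C)C)cc(O)c3c(=O)c2O)ccc1O | target

**Step count and risks**

Total step count: 11. Longest linear sequence: 9 (steps 1–6, 9, 10, 11).

Steps most likely to fail:

1. Step 9. Oxidative addition into the electron-rich, doubly ortho-substituted iodophenoxide may be slow, which would let diethylamine capture the aroyl-palladium as an amide or let the alkyne couple without CO and close to a benzofuran. Closure could also leak to the 5-exo mode, or Pd(0) could ionise the prenyl ether. The fallback makes the same three bonds without palladium or CO; it sets out from 13 and 10 and comes back at 16. Alkyne 13 would be formylated (n-BuLi, then DMF) to 3-{3-methoxy-4-[(triisopropylsilyl)oxy]phenyl}prop-2-ynal F1. Iodophenol 10 would be deprotonated with MeMgCl and subjected to iodine–magnesium exchange with i-PrMgCl·LiCl to give the arylmagnesium phenoxide F2, which should add to F1 to give the racemic diaryl propargylic alcohol F3. Oxidation with MnO2 should give ynone 14, now isolated, and diethylamine in ethanol should close it through 15 to 16.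

2. Step 6. Discrimination between the two phenoxides may be incomplete, giving the regioisomeric ether and the bis-ether, and some C-prenylation may occur. The fallback postpones prenylation until the ring closure has told the two oxygens apart; it sets out from 7 and comes back at 16. Diol 7 would be acetylated (Ac2O, pyridine) to 4-iodo-2-methoxy-5-[(triisopropylsilyl)oxy]-1,3-phenylene diacetate F4. Carbonylative annulation of F4 with 13 under the step 9 conditions, in which diethylamine removes both acetyl groups in the flask and only the oxygen ortho to the new carbonyl can close ring C, should give the 7-hydroxyflavone F5. Its single free phenol would then be alkylated with 8 (K2CO3, acetone) to give 16.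

3. Step 10. Lithiation at C3 may be incomplete or may compete with deprotonation at the O–CH2 of the prenyl ether or with amide addition at C2, and the peroxide step may begin to epoxidise the prenyl alkene. The fallback introduces the oxygen through the flavanone enolate; it sets out from 16 and comes back at 19. Conjugate reduction of 16 with K-Selectride (THF, −78 °C) would give the potassium flavanone enolate F6, which would be hydroxylated in the flask with 2-(phenylsulfonyl)-3-phenyloxaziridine to the racemic trans-3-hydroxyflavanone F7. Dess–Martin oxidation of the C3 carbinol should give the 3,4-dione, whose enol tautomer is 19.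

**Further compounds**

F1 | step 9 | 3-{3-methoxy-4-[(triisopropylsilyl)oxy]phenyl}prop-2-ynal | O=CC#Cc1ccc(O[Si](C(C)C)(C(C)C)C(C)C)c(OC)c1
F2 | step 9 | chloromagnesium 2-(chloromagnesio)-6-methoxy-5-[(3-methylbut-2-en-1-yl)oxy]-3-[(triisopropylsilyl)oxy]phenoxide | COc1c(O[Mg]Cl)c([Mg]Cl)c(O[Si](C(C)C)(C(C)C)C(C)C)cc1OCC=C(C)C
F3 | step 9 | racemic 2-(1-hydroxy-3-{3-methoxy-4-[(triisopropylsilyl)oxy]phenyl}prop-2-yn-1-yl)-6-methoxy-5-[(3-methylbut-2-en-1-yl)oxy]-3-[(triisopropylsilyl)oxy]phenol | COc1cc(C#CC(O)c2c(O)c(OC)c(OCC=C(C)C)cc2O[Si](C(C)C)(C(C)C)C(C)C)ccc1O[Si](C(C)C)(C(C)C)C(C)C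
F4 | step 6 | 4-iodo-2-methoxy-5-[(triisopropylsilyl)oxy]-1,3-phenylene diacetate | COc1c(OC(C)=O)cc(O[Si](C(C)C)(C(C)C)C(C)C)c(I)c1OC(C)=O
F5 | step 6 | 7-hydroxy-8-methoxy-2-{3-methoxy-4-[(triisopropylsilyl)oxy]phenyl}-5-[(triisopropylsilyl)oxy]-4H-chromen-4-one | COc1cc(-c2cc(=O)c3c(O[Si](C(C)C)(C(C)C)C(C)C)cc(O)c(OC)c3o2)ccc1O[Si](C(C)C)(C(C)C)C(C)C
F6 | step 10 | potassium enolate of the flavanone from 16 (racemic at C2) | COc1cc(C2C=C([O-])c3c(O[Si](C(C)C)(C(C)C)C(C)C)cc(OCC=C(C)C)c(OC)c3O2)ccc1O[Si](C(C)C)(C(C)C)C(C)C.[K+]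
F7 | step 10 | racemic trans-3-hydroxy-8-methoxy-2-{3-methoxy-4-[(triisopropylsilyl)oxy]phenyl}-7-[(3-methylbut-2-en-1-yl)oxy]-5-[(triisopropylsilyl)oxy]chroman-4-one (one enantiomer drawn) | COc1cc([C@@H]2[C@@H](O)C(=O)c3c(O[Si](C(C)C)(C(C)C)C(C)C)cc(OCC=C(C)C)c(OC)c3O2)ccc1O[Si](C(C)C)(C(C)C)C(C)C
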